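Ring A is fully substituted, and its two adjacent carbons C8a and C4a carry the ring oxygen O1 and the acyl carbon C4. The route disconnects exactly these two bonds: an aryne spanning C4a≡C8a inserts into the O–C(=O) bond of a chiral β-silyloxy acid, giving C8a–O1 and C4a–C4 in one operation as an ortho-hydroxyaryl ketone that already holds every carbon of the target. The aryne precursor is a hexasubstituted 2-(trimethylsilyl)aryl triflate bearing two prenyl groups and two MOM ethers; the acid carries the future C2 stereocentre, set by asymmetric transfer hydrogenation. Desilylation, Mitsunobu closure of O1–C2 with inversion and acetal removal finish the flavanone.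

Key step: step 13

Remark: the target is (2S); because the closing Mitsunobu reaction inverts the carbinol carbon, the acid is made as the (R) enantiomer, and the three ring A oxygens are told apart only at the silyl shift, where symmetry removes any need for selectivity.

Step 1
Reactants: 1 phloroglucinol
Product: 2 1,3,5-tris(methoxymethoxy)benzene
Conditions: NaH, MOMCl, DMF, 0 °C → rt
Reagents that add atoms: chloromethyl methyl ether, COCCl
Why: Williamson-type O-alkylation of the sodium phenoxide with the hard electrophile MOMCl caps all three oxygens as acetals, which later direct metalation and resist organolithiums.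

Step 2
Reactants: 2 1,3,5-tris(methoxymethoxy)benzene; 3 prenyl bromide (1-bromo-3-methylbut-2-ene)
Product: 5 1,3,5-tris(methoxymethoxy)-2-(3-methylbut-2-enyl)benzene, via aryllithium 4 (not isolated)
Conditions: n-BuLi, TMEDA, THF, 0 °C; then CuI (10 mol%), 3, −78 °C → rt
Reagents that add atoms: none
Why: Directed ortho-metalation at a carbon flanked by two acetal oxygens gives aryllithium 4, whose copper-catalysed SN2 allylation with prenyl bromide should deliver the linear prenyl group.

Step 3
Reactants: 5 1,3,5-tris(methoxymethoxy)-2-(3-methylbut-2-enyl)benzene; 3 prenyl bromide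
Product: 7 1,3,5-tris(methoxymethoxy)-2,4-bis(3-methylbut-2-enyl)benzene, via aryllithium 6 (not isolated)
Conditions: n-BuLi, TMEDA, THF, 0 °C; then CuI (10 mol%), 3, −78 °C → rt
Reagents that add atoms: none
Why: A second directed ortho-metalation at one of the two symmetry-equivalent C–H positions between acetal oxygens, followed by the same copper-catalysed allylation, can give only one diprenyl isomer.

Step 4
Reactants: 7 1,3,5-tris(methoxymethoxy)-2,4-bis(3-methylbut-2-enyl)benzene
Product: 9 2-bromo-1,3,5-tris(methoxymethoxy)-4,6-bis(3-methylbut-2-enyl)benzene, via aryllithium 8 (not isolated)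
Conditions: n-BuLi, TMEDA, THF, 0 °C; then BrCH2CH2Br, −78 °C → rt
Reagents that add atoms: 1,2-dibromoethane, BrCCBr
Why: Directed ortho-metalation of the last ring C–H and bromine transfer from 1,2-dibromoethane to the aryllithium installs the halogen without any electrophilic bromine that could attack the prenyl alkenes.

Step 5
Reactants: 9 2-bromo-1,3,5-tris(methoxymethoxy)-4,6-bis(3-methylbut-2-enyl)benzene
Product: 10 2-bromo-4,6-bis(3-methylbut-2-enyl)benzene-1,3,5-triol
Conditions: 3 M aq. HCl/MeOH (1:5), 40 °C, argon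
Reagents that add atoms: none
Why: Acid-catalysed acetal methanolysis frees the three phenols; at this acid strength and temperature the trisubstituted alkenes should not be protonated at a competing rate.

Step 6
Reactants: 10 2-bromo-4,6-bis(3-methylbut-2-enyl)benzene-1,3,5-triol
Product: 15 3,5-dihydroxy-2,4-bis(3-methylbut-2-enyl)-6-(trimethylsilyl)phenyl trifluoromethanesulfonate, via tris(trimethylsilyl) ether 11 (not isolated), via aryllithium 12 (not isolated), via lithium phenoxide 13 (not isolated), via bis(trimethylsilyloxy) triflate 14 (not isolated)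
Conditions: HMDS, THF, 70 °C, evaporate; n-BuLi, THF, −78 °C; Tf2O, −78 → 0 °C; then AcOH, H2O, THF, 0 °C
Reagents that add atoms: hexamethyldisilazane, C[Si](C)(C)N[Si](C)(C)C; trifluoromethanesulfonic anhydride, O=S(=O)(OS(=O)(=O)C(F)(F)F)C(F)(F)F
Why: Exhaustive O-silylation, bromine–lithium exchange and an anionic 1,3 oxygen-to-carbon silyl shift (retro-Brook rearrangement) move one trimethylsilyl group onto the ring and unmask a single phenoxide, which is trapped as the triflate; since the two silyloxy groups beside the lithiated carbon are equivalent by symmetry, the three oxygens are told apart without any selectivity, and the two remaining O–Si bonds are hydrolysed in the mild acidic work-up.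

Step 7
Reactants: 15 3,5-dihydroxy-2,4-bis(3-methylbut-2-enyl)-6-(trimethylsilyl)phenyl trifluoromethanesulfonate
Product: 16 3,5-bis(methoxymethoxy)-2,4-bis(3-methylbut-2-enyl)-6-(trimethylsilyl)phenyl trifluoromethanesulfonate
Conditions: MOMCl, iPr2NEt, CH2Cl2, 0 °C → rt
Reagents that add atoms: chloromethyl methyl ether, COCCl
Why: Williamson-type O-alkylation of the two phenols with MOMCl under a hindered amine base, weak enough that no free phenoxide should build up next to silicon and trigger silyl migration with loss of triflate.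

Step 8
Reactants: 17 1-(3,4-dihydroxyphenyl)ethanone (3',4'-dihydroxyacetophenone)
Product: 18 1-[3,4-bis(methoxymethoxy)phenyl]ethanone
Conditions: MOMCl, iPr2NEt, CH2Cl2, 0 °C → rt
Reagents that add atoms: chloromethyl methyl ether, COCCl
Why: Williamson-type acetal formation protects the catechol so that it survives base, hydride transfer, fluoride and the Mitsunobu reagents.

Step 9
Reactants: 18 1-[3,4-bis(methoxymethoxy)phenyl]ethanone
Product: 19 ethyl 3-[3,4-bis(methoxymethoxy)phenyl]-3-oxopropanoate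
Conditions: NaH, (EtO)2CO, THF, reflux; then AcOH
Reagents that add atoms: diethyl carbonate, CCOC(=O)OCC
Why: Crossed Claisen condensation of the ketone enolate with diethyl carbonate, driven to completion by deprotonation of the β-keto ester formed.

Step 10
Reactants: 19 ethyl 3-[3,4-bis(methoxymethoxy)phenyl]-3-oxopropanoate
Product: 20 ethyl (R)-3-[3,4-bis(methoxymethoxy)phenyl]-3-hydroxypropanoate
Conditions: RuCl(p-cymene)[(R,R)-TsDPEN] (1 mol%), HCO2H/Et3N (5:2), EtOAc, 30 °C
Reagents that add atoms: none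
Why: Noyori asymmetric transfer hydrogenation; the (R,R)-TsDPEN ruthenium hydride delivers hydrogen to the ketone face fixed by the aryl CH/π contact in the six-membered outer-sphere transition state, which should set the (R) carbinol centre as it does for simple aryl ketones.

Step 11
Reactants: 20 ethyl (R)-3-[3,4-bis(methoxymethoxy)phenyl]-3-hydroxypropanoate
Product: 21 ethyl (R)-3-[3,4-bis(methoxymethoxy)phenyl]-3-(triisopropylsilyloxy)propanoate
Conditions: TIPSOTf, 2,6-lutidine, CH2Cl2, −78 → 0 °C
Reagents that add atoms: triisopropylsilyl trifluoromethanesulfonate, CC(C)[Si](OS(=O)(=O)C(F)(F)F)(C(C)C)C(C)C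
Why: Silylation of the secondary alcohol with the silyl triflate and a hindered pyridine base at low temperature, fast enough to leave the aryl acetals untouched.

Step 12
Reactants: 21 ethyl (R)-3-[3,4-bis(methoxymethoxy)phenyl]-3-(triisopropylsilyloxy)propanoate
Product: 22 (R)-3-[3,4-bis(methoxymethoxy)phenyl]-3-(triisopropylsilyloxy)propanoic acid
Conditions: LiOH, THF/EtOH/H2O, rt; then 0.5 M aq. HCl to pH 4, 0 °C
Reagents that add atoms: lithium hydroxide, [Li+].[OH-]
Why: Saponification of the ethyl ester; the silyloxide is a poor leaving group at room temperature so no cinnamate should form, and acidification only to pH 4 spares the acetals and the silyl ether.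

Step 13
Reactants: 16 3,5-bis(methoxymethoxy)-2,4-bis(3-methylbut-2-enyl)-6-(trimethylsilyl)phenyl trifluoromethanesulfonate; 22 (R)-3-[3,4-bis(methoxymethoxy)phenyl]-3-(triisopropylsilyloxy)propanoic acid
Product: 24 (R)-3-[3,4-bis(methoxymethoxy)phenyl]-1-[2-hydroxy-4,6-bis(methoxymethoxy)-3,5-bis(3-methylbut-2-enyl)phenyl]-3-(triisopropylsilyloxy)propan-1-one, via aryne 23 (not isolated)
Conditions: 16 (1.3 equiv), CsF (4 equiv), THF, 110 °C, sealed tube
Reagents that add atoms: none
Why: Fluoride attacks silicon of 16 and triflate leaves, giving aryne 23 (C4a≡C8a); the cesium carboxylate of 22 adds through oxygen to C8a, and the aryl anion formed at C4a attacks the neighbouring ester carbonyl through a four-membered alkoxide that opens to the C4a ketone and the C8a phenoxide, so C8a–O1 and C4a–C4 arise in one operation. The closest known reaction type is the fluoride-induced insertion of arynes into the C–O bond of carboxylic acids to give ortho-hydroxyaryl ketones (O-arylation followed by an anionic Fries-type acyl shift). No ring is closed and no stereocentre is formed; the carbinol carbon of the acid (the future C2) is not enolisable and is a spectator. The step needs regioselective addition to an unsymmetrical aryne: the C5 OMOM group polarises and distorts the triple bond so that the nucleophile adds to the remote carbon C8a and charge builds at C4a beside the oxygen, which should outweigh the modest shielding of C8a by the C8 prenyl methylene. It also needs the acyl shift to outrun protonation of the aryl anion (aprotic THF, acid present only as its carboxylate in excess CsF) and the β-oxygen to stay in place, for which the triisopropylsilyl ether is chosen as a poor leaving group and the most fluoride-resistant common silyl ether.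

Step 14
Reactants: 24 (R)-3-[3,4-bis(methoxymethoxy)phenyl]-1-[2-hydroxy-4,6-bis(methoxymethoxy)-3,5-bis(3-methylbut-2-enyl)phenyl]-3-(triisopropylsilyloxy)propan-1-one
Product: 25 (R)-3-[3,4-bis(methoxymethoxy)phenyl]-3-hydroxy-1-[2-hydroxy-4,6-bis(methoxymethoxy)-3,5-bis(3-methylbut-2-enyl)phenyl]propan-1-one
Conditions: TBAF, AcOH (1:1), THF, 0 °C → rt
Reagents that add atoms: none
Why: Fluoride-mediated cleavage of the Si–O bond, buffered with acetic acid so that the β-hydroxy ketone is not exposed to basic fluoride that could cause retro-aldol cleavage or dehydration.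

Step 15
Reactants: 25 (R)-3-[3,4-bis(methoxymethoxy)phenyl]-3-hydroxy-1-[2-hydroxy-4,6-bis(methoxymethoxy)-3,5-bis(3-methylbut-2-enyl)phenyl]propan-1-one
Product: 26 (2S)-2-[3,4-bis(methoxymethoxy)phenyl]-5,7-bis(methoxymethoxy)-6,8-bis(3-methylbut-2-enyl)chroman-4-one
Conditions: PPh3, DIAD, THF, 0 °C → rt
Reagents that add atoms: none
Why: Intramolecular Mitsunobu etherification: the phenol oxygen O1 displaces the alkoxyphosphonium at C2 in an SN2 6-exo-tet closure with inversion, which should turn the (R) carbinol into the (2S) flavanone.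

Step 16
Reactants: 26 (2S)-2-[3,4-bis(methoxymethoxy)phenyl]-5,7-bis(methoxymethoxy)-6,8-bis(3-methylbut-2-enyl)chroman-4-one
Product: 27 6,8-diprenyleriodictyol, (2S)-2-(3,4-dihydroxyphenyl)-5,7-dihydroxy-6,8-bis(3-methylbut-2-enyl)chroman-4-one
Conditions: 3 M aq. HCl/MeOH (1:10), 40 °C, argon
Reagents that add atoms: none
Why: Acid-catalysed acetal methanolysis removes all four MOM groups; flavanones open and racemise under base but not under dilute acid, so the configuration at C2 should be retained.

Compound list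
1 | phloroglucinol | Oc1cc(O)cc(O)c1 | starting material
2 | 1,3,5-tris(methoxymethoxy)benzene | COCOc1cc(OCOC)cc(OCOC)c1 | intermediate
3 | prenyl bromide (1-bromo-3-methylbut-2-ene) | CC(C)=CCBr | starting material
4 | 2,4,6-tris(methoxymethoxy)phenyllithium | [Li]c1c(OCOC)cc(OCOC)cc1OCOC | intermediate
5 | 1,3,5-tris(methoxymethoxy)-2-(3-methylbut-2-enyl)benzene | COCOc1cc(OCOC)c(CC=C(C)C)c(OCOC)c1 | intermediate
6 | 2,4,6-tris(methoxymethoxy)-3-(3-methylbut-2-enyl)phenyllithium | [Li]c1c(OCOC)cc(OCOC)c(CC=C(C)C)c1OCOC | intermediate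
7 | 1,3,5-tris(methoxymethoxy)-2,4-bis(3-methylbut-2-enyl)benzene | COCOc1cc(OCOC)c(CC=C(C)C)c(OCOC)c1CC=C(C)C | intermediate
8 | 2,4,6-tris(methoxymethoxy)-3,5-bis(3-methylbut-2-enyl)phenyllithium | [Li]c1c(OCOC)c(CC=C(C)C)c(OCOC)c(CC=C(C)C)c1OCOC | intermediate
9 | 2-bromo-1,3,5-tris(methoxymethoxy)-4,6-bis(3-methylbut-2-enyl)benzene | Brc1c(OCOC)c(CC=C(C)C)c(OCOC)c(CC=C(C)C)c1OCOC | intermediate
10 | 2-bromo-4,6-bis(3-methylbut-2-enyl)benzene-1,3,5-triol | Oc1c(Br)c(O)c(CC=C(C)C)c(O)c1CC=C(C)C | intermediate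
11 | 2-bromo-4,6-bis(3-methylbut-2-enyl)-1,3,5-tris(trimethylsilyloxy)benzene | C[Si](C)(C)Oc1c(Br)c(O[Si](C)(C)C)c(CC=C(C)C)c(O[Si](C)(C)C)c1CC=C(C)C | intermediate
12 | 3,5-bis(3-methylbut-2-enyl)-2,4,6-tris(trimethylsilyloxy)phenyllithium | [Li]c1c(O[Si](C)(C)C)c(CC=C(C)C)c(O[Si](C)(C)C)c(CC=C(C)C)c1O[Si](C)(C)C | intermediate
13 | lithium 2,4-bis(3-methylbut-2-enyl)-3,5-bis(trimethylsilyloxy)-6-(trimethylsilyl)phenoxide | [Li]Oc1c([Si](C)(C)C)c(O[Si](C)(C)C)c(CC=C(C)C)c(O[Si](C)(C)C)c1CC=C(C)C | intermediate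
14 | 2,4-bis(3-methylbut-2-enyl)-3,5-bis(trimethylsilyloxy)-6-(trimethylsilyl)phenyl trifluoromethanesulfonate | C[Si](C)(C)c1c(O[Si](C)(C)C)c(CC=C(C)C)c(O[Si](C)(C)C)c(CC=C(C)C)c1OS(=O)(=O)C(F)(F)F | intermediate
15 | 3,5-dihydroxy-2,4-bis(3-methylbut-2-enyl)-6-(trimethylsilyl)phenyl trifluoromethanesulfonate | C[Si](C)(C)c1c(O)c(CC=C(C)C)c(O)c(CC=C(C)C)c1OS(=O)(=O)C(F)(F)F | intermediate
16 | 3,5-bis(methoxymethoxy)-2,4-bis(3-methylbut-2-enyl)-6-(trimethylsilyl)phenyl trifluoromethanesulfonate | C[Si](C)(C)c1c(OCOC)c(CC=C(C)C)c(OCOC)c(CC=C(C)C)c1OS(=O)(=O)C(F)(F)F | intermediate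
17 | 1-(3,4-dihydroxyphenyl)ethanone | CC(=O)c1ccc(O)c(O)c1 | starting material
18 | 1-[3,4-bis(methoxymethoxy)phenyl]ethanone | CC(=O)c1ccc(OCOC)c(OCOC)c1 | intermediate
19 | ethyl 3-[3,4-bis(methoxymethoxy)phenyl]-3-oxopropanoate | CCOC(=O)CC(=O)c1ccc(OCOC)c(OCOC)c1 | intermediate
20 | ethyl (R)-3-[3,4-bis(methoxymethoxy)phenyl]-3-hydroxypropanoate | CCOC(=O)C[C@@H](O)c1ccc(OCOC)c(OCOC)c1 | intermediate
21 | ethyl (R)-3-[3,4-bis(methoxymethoxy)phenyl]-3-(triisopropylsilyloxy)propanoate | CCOC(=O)C[C@@H](O[Si](C(C)C)(C(C)C)C(C)C)c1ccc(OCOC)c(OCOC)c1 | intermediate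
22 | (R)-3-[3,4-bis(methoxymethoxy)phenyl]-3-(triisopropylsilyloxy)propanoic acid | OC(=O)C[C@@H](O[Si](C(C)C)(C(C)C)C(C)C)c1ccc(OCOC)c(OCOC)c1 | intermediate
23 | 3,5-bis(methoxymethoxy)-4,6-bis(3-methylbut-2-enyl)benzyne (1,2-didehydrobenzene) | CC(C)=CCC1=C(OCOC)C(CC=C(C)C)=C(OCOC)C#C1 | intermediate
24 | (R)-3-[3,4-bis(methoxymethoxy)phenyl]-1-[2-hydroxy-4,6-bis(methoxymethoxy)-3,5-bis(3-methylbut-2-enyl)phenyl]-3-(triisopropylsilyloxy)propan-1-one | CC(C)=CCc1c(O)c(C(=O)C[C@@H](O[Si](C(C)C)(C(C)C)C(C)C)c2ccc(OCOC)c(OCOC)c2)c(OCOC)c(CC=C(C)C)c1OCOC | intermediate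
25 | (R)-3-[3,4-bis(methoxymethoxy)phenyl]-3-hydroxy-1-[2-hydroxy-4,6-bis(methoxymethoxy)-3,5-bis(3-methylbut-2-enyl)phenyl]propan-1-one | CC(C)=CCc1c(O)c(C(=O)C[C@@H](O)c2ccc(OCOC)c(OCOC)c2)c(OCOC)c(CC=C(C)C)c1OCOC | intermediate
26 | (2S)-2-[3,4-bis(methoxymethoxy)phenyl]-5,7-bis(methoxymethoxy)-6,8-bis(3-methylbut-2-enyl)chroman-4-one | CC(C)=CCc1c(OCOC)c(CC=C(C)C)c2c(c1OCOC)C(=O)C[C@@H](c1ccc(OCOC)c(OCOC)c1)O2 | intermediate
27 | 6,8-diprenyleriodictyol, (2S)-2-(3,4-dihydroxyphenyl)-5,7-dihydroxy-6,8-bis(3-methylbut-2-enyl)chroman-4-one | CC(C)=CCc1c(O)c(CC=C(C)C)c2c(c1O)C(=O)C[C@@H](c1ccc(O)c(O)c1)O2 | target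

Total step count: 16.
Longest linear sequence: 11 steps (steps 1–7, then 13–16); the acid branch (steps 8–12) joins at step 13.

Steps most likely to fail

Step 13 (aryne insertion). The aryl anion may be protonated before the acyl shift, so that only O-arylation occurs. The carboxylate may also add to the other aryne carbon, or hot fluoride may strip or eliminate the β-silyloxy group. The fallback makes the same ketone by organolithium acylation, setting out from 7 and 22 and returning at 24. Acid 22 is coupled with MeNHOMe·HCl (EDC·HCl, HOBt, iPr2NEt, CH2Cl2) to give (R)-3-[3,4-bis(methoxymethoxy)phenyl]-N-methoxy-N-methyl-3-(triisopropylsilyloxy)propanamide F1. Arene 7 is lithiated as in step 4 to aryllithium 8, which should add to F1 (THF, −78 °C) to give (R)-3-[3,4-bis(methoxymethoxy)phenyl]-1-[2,4,6-tris(methoxymethoxy)-3,5-bis(3-methylbut-2-enyl)phenyl]-3-(triisopropylsilyloxy)propan-1-one F2. MgBr2·OEt2 (Et2O/CH2Cl2, 0 °C) should then remove one of the two symmetry-equivalent ortho MOM groups by chelation to the ketone, which gives 24.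

Step 15 (Mitsunobu closure). The activated oxygen may be lost by E1cB elimination toward the chalcone, or the electron-rich benzylic oxyphosphonium may ionise in part, eroding the configuration at C2. The fallback gives up stereospecific closure for a kinetic resolution, setting out from 25 and returning at 26. KOH in aqueous EtOH at rt should dehydrate 25 to (E)-3-[3,4-bis(methoxymethoxy)phenyl]-1-[2-hydroxy-4,6-bis(methoxymethoxy)-3,5-bis(3-methylbut-2-enyl)phenyl]prop-2-en-1-one F3. NaOAc in refluxing EtOH should cyclise it by oxa-Michael addition to racemic 2-[3,4-bis(methoxymethoxy)phenyl]-5,7-bis(methoxymethoxy)-6,8-bis(3-methylbut-2-enyl)chroman-4-one F4. Asymmetric transfer hydrogenation with RhCl(Cp*)[(R,R)-TsDPEN] in HCO2H/Et3N/EtOAc is then expected to reduce the (2R) enantiomer faster, to cis-(2R,4R)-2-[3,4-bis(methoxymethoxy)phenyl]-5,7-bis(methoxymethoxy)-6,8-bis(3-methylbut-2-enyl)chroman-4-ol F5. The unreacted (2S) ketone 26 is separated by chromatography.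

Step 7 (MOM protection next to silicon and triflate). Deprotonation of the phenol beside the trimethylsilyl group may start a carbon-to-oxygen silyl migration with expulsion of triflate, releasing the aryne early, or alkylation of this crowded phenol may stall. The fallback installs the triflate last, setting out from lithium phenoxide 13 (made from 10 as in step 6) and returning at 16. Phenoxide 13 is quenched with AcCl instead of Tf2O to give 2,4-bis(3-methylbut-2-enyl)-3,5-bis(trimethylsilyloxy)-6-(trimethylsilyl)phenyl acetate F6. Work-up with AcOH/H2O/THF should give 3,5-dihydroxy-2,4-bis(3-methylbut-2-enyl)-6-(trimethylsilyl)phenyl acetate F7. MOMCl/iPr2NEt then gives 3,5-bis(methoxymethoxy)-2,4-bis(3-methylbut-2-enyl)-6-(trimethylsilyl)phenyl acetate F8. K2CO3 in MeOH frees 3,5-bis(methoxymethoxy)-2,4-bis(3-methylbut-2-enyl)-6-(trimethylsilyl)phenol F9. NaH and PhNTf2 (THF, 0 °C) convert F9 into 16; with no triflate present while a phenoxide exists, the silyl migration has no outlet.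

Further compounds
F1 | step 13 | (R)-3-[3,4-bis(methoxymethoxy)phenyl]-N-methoxy-N-methyl-3-(triisopropylsilyloxy)propanamide | CON(C)C(=O)C[C@@H](O[Si](C(C)C)(C(C)C)C(C)C)c1ccc(OCOC)c(OCOC)c1
F2 | step 13 | (R)-3-[3,4-bis(methoxymethoxy)phenyl]-1-[2,4,6-tris(methoxymethoxy)-3,5-bis(3-methylbut-2-enyl)phenyl]-3-(triisopropylsilyloxy)propan-1-one | COCOc1c(CC=C(C)C)c(OCOC)c(CC=C(C)C)c(OCOC)c1C(=O)C[C@@H](O[Si](C(C)C)(C(C)C)C(C)C)c1ccc(OCOC)c(OCOC)c1
F3 | step 15 | (E)-3-[3,4-bis(methoxymethoxy)phenyl]-1-[2-hydroxy-4,6-bis(methoxymethoxy)-3,5-bis(3-methylbut-2-enyl)phenyl]prop-2-en-1-one | CC(C)=CCc1c(O)c(C(=O)/C=C/c2ccc(OCOC)c(OCOC)c2)c(OCOC)c(CC=C(C)C)c1OCOC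
F4 | step 15 | racemic 2-[3,4-bis(methoxymethoxy)phenyl]-5,7-bis(methoxymethoxy)-6,8-bis(3-methylbut-2-enyl)chroman-4-one | CC(C)=CCc1c(OCOC)c(CC=C(C)C)c2c(c1OCOC)C(=O)CC(c1ccc(OCOC)c(OCOC)c1)O2
F5 | step 15 | (2R,4R)-2-[3,4-bis(methoxymethoxy)phenyl]-5,7-bis(methoxymethoxy)-6,8-bis(3-methylbut-2-enyl)chroman-4-ol | CC(C)=CCc1c(OCOC)c(CC=C(C)C)c2c(c1OCOC)[C@H](O)C[C@H](c1ccc(OCOC)c(OCOC)c1)O2
F6 | step 7 | 2,4-bis(3-methylbut-2-enyl)-3,5-bis(trimethylsilyloxy)-6-(trimethylsilyl)phenyl acetate | CC(=O)Oc1c([Si](C)(C)C)c(O[Si](C)(C)C)c(CC=C(C)C)c(O[Si](C)(C)C)c1CC=C(C)C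
F7 | step 7 | 3,5-dihydroxy-2,4-bis(3-methylbut-2-enyl)-6-(trimethylsilyl)phenyl acetate | CC(=O)Oc1c([Si](C)(C)C)c(O)c(CC=C(C)C)c(O)c1CC=C(C)C
F8 | step 7 | 3,5-bis(methoxymethoxy)-2,4-bis(3-methylbut-2-enyl)-6-(trimethylsilyl)phenyl acetate | CC(=O)Oc1c([Si](C)(C)C)c(OCOC)c(CC=C(C)C)c(OCOC)c1CC=C(C)C
F9 | step 7 | 3,5-bis(methoxymethoxy)-2,4-bis(3-methylbut-2-enyl)-6-(trimethylsilyl)phenol | Oc1c([Si](C)(C)C)c(OCOC)c(CC=C(C)C)c(OCOC)c1CC=C(C)C
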